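**Retrosynthetic overview**

1. Polonidine A (14) is traced back to the bis-indoline 12 by adding H2 across C2–C3 of both five-membered rings (forward: dehydrogenation with MnO2).
2. The feature the route rests on: in each indole the aryl bond C3a=C7a, N1 and C2=C3 form an N-aryl enamine, so the N1 lone pair and two double bonds hold six electrons with C3 and C3a as termini. Both five-membered rings are therefore cut at C3–C3a, giving the open-chain bis-enamine 10, in which C2, C3, the bridging CH2, C3' and C2' are one five-carbon chain.
3. 10 is traced back to the glutaric bis-anilide 8 (amide-to-enamine reduction). This replaces condensation with glutaraldehyde, which would be slow on the hindered N-tert-alkylaniline and would need a Lewis acid able to trigger a 3-aza-Cope shift of the N-allyl enamine.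
4. 8 comes from glutaryl dichloride 5 and N-(2-methylbut-3-en-2-yl)aniline 4; 4 comes from aniline 1 and 3-chloro-3-methylbut-1-yne 2 (copper-catalysed propargylation, then semihydrogenation).
5. Ring order: the benzene rings arrive with aniline; the two nitrogen five-membered rings are closed one after the other in the same irradiation (step 5) and aromatised together (step 6).

Key step: step 5

Remark on the chemistry: the enamine double bonds of 10 are written E, the less hindered geometry expected from step 4; the geometry has no bearing on step 5. Compound 12 is written without configuration at C3 and C3', because meso and racemic forms are expected together and both centres are removed in step 6.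

**Route**

Step 1
Reactants: 1 aniline; 2 3-chloro-3-methylbut-1-yne
Product: 3 N-(2-methylbut-3-yn-2-yl)aniline
Conditions: CuCl (10 mol%), Cu powder (cat.), Et3N, THF, 0 °C to rt
Reagents that add atoms: none
Why: Copper-catalysed propargylic amination (Hennion-type substitution), in which the copper acetylide of 2 loses chloride and aniline attacks the tertiary carbon, the bulk of the new group stopping the reaction at monoalkylation.

Step 2
Reactants: 3 N-(2-methylbut-3-yn-2-yl)aniline
Product: 4 N-(2-methylbut-3-en-2-yl)aniline
Conditions: H2 (1 atm), Pd/CaCO3 poisoned with Pb(OAc)2, quinoline, EtOAc, rt, stopped after one equivalent of H2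
Reagents that add atoms: none
Why: Lindlar semihydrogenation should stop at the terminal alkene, and the adjacent quaternary carbon rules out alkene migration.

Step 3
Reactants: 4 N-(2-methylbut-3-en-2-yl)aniline (2.1 equiv); 5 pentanedioyl dichloride (glutaryl dichloride)
Product: 8 N1,N5-bis(2-methylbut-3-en-2-yl)-N1,N5-diphenylpentanediamide, via lithium anilide 6 (not isolated), via mono-amide acid chloride 7 (not isolated)
Conditions: n-BuLi (2.05 equiv), THF, −78 °C; then 5 (1.0 equiv), −78 °C to rt
Reagents that add atoms: none
Why: N-acylation of a lithium anilide by a diacid chloride (nucleophilic acyl substitution), where deprotonation makes the hindered nitrogen nucleophilic enough and keeps the medium free of acid, so the tertiary allylic N–C bond is not ionised.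

Step 4
Reactants: 8 N1,N5-bis(2-methylbut-3-en-2-yl)-N1,N5-diphenylpentanediamide
Product: 10 (1E,4E)-N1,N5-bis(2-methylbut-3-en-2-yl)-N1,N5-diphenylpenta-1,4-diene-1,5-diamine, via bis(N,O-silyl acetal) 9 (not isolated)
Conditions: IrCl(CO)(PPh3)2 (2 mol%), (HMe2Si)2O (4.4 equiv), toluene, rt, Ar; volatiles removed, short pad of basic alumina under Ar, used at once and kept cold
Reagents that add atoms: none
Why: Iridium-catalysed hydrosilylation of each tertiary amide to its N,O-silyl acetal and loss of silanol across the α-CH2 is the known amide-to-enamine reduction, and because it runs neutral at room temperature it should avoid the acid- or heat-promoted 3-aza-Cope shift of the N-allyl enamine and give the less hindered E double bonds.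

Step 5
Reactants: 10 (1E,4E)-N1,N5-bis(2-methylbut-3-en-2-yl)-N1,N5-diphenylpenta-1,4-diene-1,5-diamine
Product: 12 3,3'-methylenebis[1-(2-methylbut-3-en-2-yl)indoline] (meso plus racemic), via mono-indoline enamine 11 (not isolated)
Conditions: hν (medium-pressure Hg lamp, Pyrex filter, λ > 290 nm), degassed Et2O (0.005 M), Ar, 10–15 °C, followed to full conversion of 11
Reagents that add atoms: none
Why: Light absorbed by each N-aryl enamine unit (N1 lone pair, C2=C3 and the ring bond C3a=C7a, six electrons) should bring about conrotatory closure between C3 and C3a to a short-lived zwitterion with a cyclohexadiene ring, which regains the benzene ring by a suprafacial 1,4-shift of the C3a hydrogen to C2. The closest known reaction is the non-oxidative photocyclisation of N-alkyl-N-aryl enamines to indolines, run here at both ends of one molecule, first to 11 and then to 12. Each five-membered ring (N1, C2, C3, C3a, C7a) is closed by this six-electron conrotatory electrocyclisation and not by ionic or radical attack on the arene. The stereocentres at C3 and C3' have no controlling element, since the substrate is achiral, the C3a centre created alongside is lost on rearomatisation and C2 ends as CH2, so meso and racemic 12 should form together and both centres vanish in step 6. The step needs chemoselectivity for the enamine–arene chromophore over the two vinyl groups and over cleavage of the tertiary allylic N–C bonds: the vinyl groups sit behind a quaternary carbon and do not absorb above 290 nm, no acid, metal or heat is present, and the bulky N-substituent should hold C3 and the ortho carbon on the same side of nitrogen. Enamine geometry needs no control, because E and Z forms interconvert under the lamp and lead to the same indoline.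

Step 6
Reactants: 12 3,3'-methylenebis[1-(2-methylbut-3-en-2-yl)indoline]
Product: 14 polonidine A, via indolyl-indolinyl methane 13 (not isolated)
Conditions: activated MnO2 (excess), CH2Cl2, rt, stopped when 13 is consumed
Reagents that add atoms: none
Why: Dehydrogenation of N-alkylindolines to indoles with activated MnO2 is driven by aromatisation, should leave the vinyl groups and the tertiary N–C bonds untouched, and removes both C3 stereocentres.

**Compound list**

1 | aniline | Nc1ccccc1 | starting material
2 | 3-chloro-3-methylbut-1-yne | C#CC(C)(C)Cl | starting material
3 | N-(2-methylbut-3-yn-2-yl)aniline | C#CC(C)(C)Nc1ccccc1 | intermediate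
4 | N-(2-methylbut-3-en-2-yl)aniline | C=CC(C)(C)Nc1ccccc1 | intermediate
5 | pentanedioyl dichloride (glutaryl dichloride) | O=C(Cl)CCCC(=O)Cl | starting material
6 | lithium N-(2-methylbut-3-en-2-yl)anilide | [Li]N(c1ccccc1)C(C)(C)C=C | intermediate (not isolated)
7 | 5-[(2-methylbut-3-en-2-yl)(phenyl)amino]-5-oxopentanoyl chloride | C=CC(C)(C)N(c1ccccc1)C(=O)CCCC(=O)Cl | intermediate (not isolated)
8 | N1,N5-bis(2-methylbut-3-en-2-yl)-N1,N5-diphenylpentanediamide | C=CC(C)(C)N(c1ccccc1)C(=O)CCCC(=O)N(c1ccccc1)C(C)(C)C=C | intermediate
9 | N1,N5-bis(2-methylbut-3-en-2-yl)-N1,N5-diphenyl-1,5-bis[(1,1,3,3-tetramethyldisiloxanyl)oxy]pentane-1,5-diamine (diastereomer mixture) | C=CC(C)(C)N(c1ccccc1)C(O[Si](C)(C)O[SiH](C)C)CCCC(O[Si](C)(C)O[SiH](C)C)N(c1ccccc1)C(C)(C)C=C | intermediate (not isolated)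
10 | (1E,4E)-N1,N5-bis(2-methylbut-3-en-2-yl)-N1,N5-diphenylpenta-1,4-diene-1,5-diamine | C=CC(C)(C)N(/C=C/C/C=C/N(c1ccccc1)C(C)(C)C=C)c1ccccc1 | intermediate (key-step precursor)
11 | N-(2-methylbut-3-en-2-yl)-N-{(E)-3-[1-(2-methylbut-3-en-2-yl)indolin-3-yl]prop-1-en-1-yl}aniline (racemic) | C=CC(C)(C)N1CC(C/C=C/N(c2ccccc2)C(C)(C)C=C)c2ccccc21 | intermediate (not isolated)
12 | 3,3'-methylenebis[1-(2-methylbut-3-en-2-yl)indoline] (meso and racemic forms, configuration at C3 and C3' not defined) | C=CC(C)(C)N1CC(CC2CN(C(C)(C)C=C)c3ccccc23)c2ccccc21 | intermediate (key-step product)
13 | 1-(2-methylbut-3-en-2-yl)-3-{[1-(2-methylbut-3-en-2-yl)indolin-3-yl]methyl}-1H-indole (racemic) | C=CC(C)(C)n1cc(CC2CN(C(C)(C)C=C)c3ccccc23)c2ccccc21 | intermediate (not isolated)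
14 | polonidine A, bis[1-(2-methylbut-3-en-2-yl)-1H-indol-3-yl]methane (no stereocentre) | C=CC(C)(C)n1cc(Cc2cn(C(C)(C)C=C)c3ccccc23)c2ccccc21 | target

**Step count and risks**

Total step count: 6. Longest linear sequence: 6 steps (from aniline).

Steps most likely to fail:

1. Step 5. Homolysis of the tertiary allylic N–C bond in the excited state (with a 1,3-shift or loss of the C5 group) may compete with ring closure. E/Z isomerisation wastes light, and the indoline formed first also absorbs and may be degraded before the second ring closes. Fallback, which sets out from 2 and returns to the route at 14: commercial indoline F1 is N-alkylated with 2 (CuCl, Et3N, THF) to 1-(2-methylbut-3-yn-2-yl)indoline F2, which is semihydrogenated (H2, Pd/CaCO3 poisoned with Pb(OAc)2, quinoline) to 1-(2-methylbut-3-en-2-yl)indoline F3 and dehydrogenated with MnO2 to 1-(2-methylbut-3-en-2-yl)-1H-indole F4. Two molecules of F4 are then joined at C3 by twofold electrophilic substitution with aqueous formaldehyde under weak acid catalysis (AcOH, EtOH, rt) to give 14.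

2. Step 4. Hydrosilylation of the two hindered anilide carbonyls may stop part-way, the N,O-silyl acetal may be reduced on to the saturated amine, the vinyl groups may be hydrosilylated, and the enamine may hydrolyse on handling. Fallback, which sets out from 4 and returns at 10: 4 (slight excess) is condensed directly with anhydrous glutaraldehyde F5 (TiCl4, Et3N, toluene, −20 °C to rt), so that both enamines are made by dehydration of the aldehyde adducts and not by reduction. The low temperature and the amine base are chosen to hold back the aza-Cope shift.

3. Step 3. Acylation at the hindered nitrogen may be slow, the anilide may act as a base on the acid chloride (ketene formation and oligomers), and the reaction may halt at the mono-amide. Fallback, which sets out from 3 and returns at 8: the slimmer alkynyl amine 3 is acylated with 5 under neutral conditions (pyridine, DMAP cat., CH2Cl2, 40 °C) to N1,N5-bis(2-methylbut-3-yn-2-yl)-N1,N5-diphenylpentanediamide F6, and both alkynes are then semihydrogenated (H2, Pd/CaCO3 poisoned with Pb(OAc)2, quinoline, EtOAc) to give 8.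

Further compounds
F1 | step 5 | indoline | C1Cc2ccccc2N1
F2 | step 5 | 1-(2-methylbut-3-yn-2-yl)indoline | C#CC(C)(C)N1CCc2ccccc21
F3 | step 5 | 1-(2-methylbut-3-en-2-yl)indoline | C=CC(C)(C)N1CCc2ccccc21
F4 | step 5 | 1-(2-methylbut-3-en-2-yl)-1H-indole | C=CC(C)(C)n1ccc2ccccc21
F5 | step 4 | glutaraldehyde (pentanedial) | O=CCCCC=O
F6 | step 3 | N1,N5-bis(2-methylbut-3-yn-2-yl)-N1,N5-diphenylpentanediamide | C#CC(C)(C)N(c1ccccc1)C(=O)CCCC(=O)N(c1ccccc1)C(C)(C)C#C
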